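**Retrosynthetic overview**

1. Target 26 comes from its O-methyl tetronate 25 by thiolate demethylation. 25 comes from N-allylhydrazone 23 by an acid-catalysed [3,3] shift with loss of N2, which makes the CH2–CH2 bond between the inner furan's side chain and the allylic carbon of the trisubstituted olefin.
2. Enabling feature: this CH2–CH2 link lies between C-4 of the inner (2,4-disubstituted) furan and the C(CH3)=CH olefin. The furylic carbon can therefore start as the hydrazone carbon of a furan-3-carbaldehyde, and the allylic carbon as the =CH2 end of an N-bound isopropenyl carbinyl unit (six-atom array C=N–N–C–C(CH3)=CH2).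
3. 23 comes from bis-furan aldehyde 21 and allylic hydrazine 22. The hydrazine is made by an azo-ene reaction on the prenyl end of 13, so ene plus [3,3] are two allylic transpositions that turn an (E)-methyl C–H into the new C–C bond.
4. 13 comes from (S)-aldehyde 7 and methyl tetronate 9 by aldol addition and dehydration; 7 comes from (R)-3-bromo-2-methylpropan-1-ol, the only source of chirality. 21 comes from 3-bromofuran and 4-bromofuran-2-carbaldehyde.
5. Ring order: no ring is built. The tetronate ring and both furans are bought intact and only joined (furan–CH2–furan, then tetronate to chain, then the two halves).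

Key step: step 13

Remark: the SMILES is read as (S) at the side-chain methyl carbon, Z at the ylidene and E at the chain olefin; compounds 1, 3, 8, 15 and 16 are taken as catalogue materials; the hydrazine-bearing carbon of 14, 22 and 23 forms as both epimers, which converge in step 13.

**Route**

Step 1
Reactants: 1 (R)-3-bromo-2-methylpropan-1-ol
Product: 2 (R)-(3-bromo-2-methylpropoxy)(tert-butyl)dimethylsilane
Conditions: TBSCl, imidazole, CH2Cl2, 0 °C to rt
Reagents that add atoms: tert-butyldimethylsilyl chloride, CC(C)(C)[Si](C)(C)Cl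
Why: Imidazole-promoted silylation of a primary alcohol; the stereocentre is not touched.

Step 2
Reactants: 2 (R)-(3-bromo-2-methylpropoxy)(tert-butyl)dimethylsilane; 3 5-bromo-2-methylpent-2-ene
Product: 5 (S)-tert-butyl[(2,7-dimethyloct-6-en-1-yl)oxy]dimethylsilane, via (4-methylpent-3-en-1-yl)magnesium bromide 4 (not isolated)
Conditions: 3, Mg, THF, rt; then 2, Li2CuCl4 (cat.), NMP, THF, 0 °C to rt
Reagents that add atoms: none
Why: Copper-catalysed sp3–sp3 Grignard cross-coupling (Kochi–Cahiez type) at a primary bromide; the stereocentre is β to the reacting carbon and keeps its geometry (R becomes S only through the change in CIP priorities).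

Step 3
Reactants: 5 (S)-tert-butyl[(2,7-dimethyloct-6-en-1-yl)oxy]dimethylsilane
Product: 6 (S)-2,7-dimethyloct-6-en-1-ol
Conditions: TBAF, THF, rt
Reagents that add atoms: none
Why: Fluoride-induced cleavage of a primary silyl ether.

Step 4
Reactants: 6 (S)-2,7-dimethyloct-6-en-1-ol
Product: 7 (S)-2,7-dimethyloct-6-enal
Conditions: Dess–Martin periodinane, NaHCO3, CH2Cl2, 0 °C to rt; used directly
Reagents that add atoms: none
Why: Buffered Dess–Martin oxidation should give the α-branched aldehyde without epimerisation.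

Step 5
Reactants: 8 3-methyltetronic acid (4-hydroxy-3-methylfuran-2(5H)-one)
Product: 9 4-methoxy-3-methylfuran-2(5H)-one
Conditions: Me2SO4, K2CO3, acetone, reflux
Reagents that add atoms: dimethyl sulfate, COS(=O)(=O)OC
Why: O-Alkylation of the vinylogous acid at O-4 masks the acidic OH and allows C-5 metalation.

Step 6
Reactants: 9 4-methoxy-3-methylfuran-2(5H)-one; 7 (S)-2,7-dimethyloct-6-enal
Product: 11 5-[(2S)-1-hydroxy-2,7-dimethyloct-6-en-1-yl]-4-methoxy-3-methylfuran-2(5H)-one (diastereomer mixture), via lithium 4-methoxy-3-methylfuran-2-olate 10 (not isolated)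
Conditions: LDA, THF, −78 °C; then 7, −78 °C; aq. NH4Cl
Reagents that add atoms: none
Why: Aldol addition of the C-5 lithiated tetronate (a vinylogous enolate); at −78 °C addition should outrun α-epimerisation of 7, and the two new stereocentres are erased in step 7.

Step 7
Reactants: 11 5-[(2S)-1-hydroxy-2,7-dimethyloct-6-en-1-yl]-4-methoxy-3-methylfuran-2(5H)-one
Product: 13 (5Z)-5-[(2S)-2,7-dimethyloct-6-en-1-ylidene]-4-methoxy-3-methylfuran-2(5H)-one, via mesylate 12 (not isolated)
Conditions: MsCl, Et3N, CH2Cl2, 0 °C; then DBU, 0 °C to rt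
Reagents that add atoms: none
Why: Mesylation followed by E1cB elimination through the acidic C-5–H; the Z ylidene (chain syn to the ring oxygen, away from the 4-methoxy group) is the thermodynamically preferred isomer, and any E isomer is removed by chromatography.

Step 8
Reactants: 13 (5Z)-5-[(2S)-2,7-dimethyloct-6-en-1-ylidene]-4-methoxy-3-methylfuran-2(5H)-one
Product: 14 di-tert-butyl 1-[(7S,8Z)-8-(3-methoxy-4-methyl-5-oxofuran-2(5H)-ylidene)-2,7-dimethyloct-1-en-3-yl]hydrazine-1,2-dicarboxylate (both C-3 epimers)
Conditions: di-tert-butyl azodicarboxylate, toluene, 80 °C, dark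
Reagents that add atoms: di-tert-butyl azodicarboxylate, CC(C)(C)OC(=O)/N=N/C(=O)OC(C)(C)C
Why: Azo-ene reaction in which nitrogen adds to the less substituted carbon of the electron-rich prenyl olefin and hydrogen is taken from a methyl group, giving the branched isopropenyl hydrazide; the acceptor-conjugated ylidene olefin should be far less reactive, and the new C–N stereocentre is unselective but is removed in step 13.

Step 9
Reactants: 15 3-bromofuran; 16 4-bromofuran-2-carbaldehyde
Product: 18 (4-bromofuran-2-yl)(furan-3-yl)methanol (racemic), via furan-3-yllithium 17 (not isolated)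
Conditions: 15, n-BuLi, THF, −78 °C; then 16, −78 °C; aq. NH4Cl
Reagents that add atoms: none
Why: Bromine–lithium exchange followed by 1,2-addition to the aldehyde, which should be much faster than exchange at the β-bromide of 16.

Step 10
Reactants: 18 (4-bromofuran-2-yl)(furan-3-yl)methanol
Product: 19 4-bromo-2-(furan-3-ylmethyl)furan
Conditions: Et3SiH, TFA, CH2Cl2, −20 to 0 °C
Reagents that add atoms: none
Why: Ionic hydrogenation of a doubly heteroaryl-stabilised carbinol through the furfuryl-type cation, which excess silane should trap quickly.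

Step 11
Reactants: 19 4-bromo-2-(furan-3-ylmethyl)furan
Product: 21 5-(furan-3-ylmethyl)furan-3-carbaldehyde, via [5-(furan-3-ylmethyl)furan-3-yl]lithium 20 (not isolated)
Conditions: n-BuLi, Et2O, −78 °C; then DMF, −78 to 0 °C; aq. NH4Cl
Reagents that add atoms: N,N-dimethylformamide, CN(C)C=O
Why: Bromine–lithium exchange at −78 °C (where the 3-furyllithium should not isomerise) and Bouveault formylation with DMF.

Step 12
Reactants: 14 di-tert-butyl 1-[(7S,8Z)-8-(3-methoxy-4-methyl-5-oxofuran-2(5H)-ylidene)-2,7-dimethyloct-1-en-3-yl]hydrazine-1,2-dicarboxylate; 21 5-(furan-3-ylmethyl)furan-3-carbaldehyde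
Product: 23 (5Z)-5-[(2S)-6-{(2E)-2-[(5-(furan-3-ylmethyl)furan-3-yl)methylidene]hydrazinyl}-2,7-dimethyloct-7-en-1-ylidene]-4-methoxy-3-methylfuran-2(5H)-one, via allylic hydrazine 22 (not isolated)
Conditions: TFA, CH2Cl2, 0 °C; evaporate; then 21, NaOAc, EtOH, rt, under Ar
Reagents that add atoms: none
Why: Acidolysis of both Boc groups followed by condensation of the free NH2 of the monoalkylhydrazine with the aldehyde to the E hydrazone; the hydrazine is air-sensitive and is therefore not isolated.

Step 13
Reactants: 23 (5Z)-5-[(2S)-6-{(2E)-2-[(5-(furan-3-ylmethyl)furan-3-yl)methylidene]hydrazinyl}-2,7-dimethyloct-7-en-1-ylidene]-4-methoxy-3-methylfuran-2(5H)-one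
Product: 25 (5Z)-5-[(2S,6E)-9-[5-(furan-3-ylmethyl)furan-3-yl]-2,7-dimethylnon-6-en-1-ylidene]-4-methoxy-3-methylfuran-2(5H)-one, via monoalkyl diazene 24 (not isolated)
Conditions: HNTf2 (10 mol%), degassed diglyme, 125 °C
Reagents that add atoms: none
Why: Protonation of the hydrazone triggers a charge-accelerated [3,3]-sigmatropic shift through the array C(furylic)=N–N–CH–C(CH3)=CH2, which bonds the hydrazone carbon to the terminal methylene, cleaves the N–C(allyl) bond and leaves monoalkyl diazene 24, which expels N2 to leave a C–H bond at the furylic carbon. The closest known reaction type is the triflimide-catalysed [3,3] rearrangement of N-allylhydrazones of aromatic aldehydes (a traceless sp3–sp3 bond construction, the catalysed form of the thermal N-allylhydrazone shift). No ring is closed. No stereocentre is created in the product: the C–N stereocentre of 23 becomes an olefin carbon (so both epimers converge), the transient stereocentre of 24 becomes CH2, and the remote (S)-centre is not involved. The step needs E geometry at the new trisubstituted olefin and survival of the furans and the ylidene tetronate. A chair transition state with the chain equatorial on the N-bearing carbon should secure the E geometry, and the basic hydrazone should buffer the catalytic acid so that no free strong acid reaches the furans.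

Step 14
Reactants: 25 (5Z)-5-[(2S,6E)-9-[5-(furan-3-ylmethyl)furan-3-yl]-2,7-dimethylnon-6-en-1-ylidene]-4-methoxy-3-methylfuran-2(5H)-one
Product: 26 (5Z)-5-[(2S,6E)-9-[5-(furan-3-ylmethyl)furan-3-yl]-2,7-dimethylnon-6-en-1-ylidene]-4-hydroxy-3-methylfuran-2(5H)-one
Conditions: n-PrSLi (from n-PrSH and n-BuLi), HMPA, rt; then dilute HCl to pH 3
Reagents that add atoms: none
Why: SN2 demethylation of the vinylogous carbonate by thiolate with the tetronate anion as leaving group; the stereocentre, both olefins and the furans are not touched.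

**Compound list**

1 | (R)-3-bromo-2-methylpropan-1-ol | OC[C@@H](C)CBr | starting material
2 | (R)-(3-bromo-2-methylpropoxy)(tert-butyl)dimethylsilane | CC(C)(C)[Si](C)(C)OC[C@@H](C)CBr | intermediate
3 | 5-bromo-2-methylpent-2-ene | CC(C)=CCCBr | starting material
4 | (4-methylpent-3-en-1-yl)magnesium bromide (formed in situ) | CC(C)=CCC[Mg]Br | intermediate
5 | (S)-tert-butyl[(2,7-dimethyloct-6-en-1-yl)oxy]dimethylsilane | CC(C)(C)[Si](C)(C)OC[C@@H](C)CCCC=C(C)C | intermediate
6 | (S)-2,7-dimethyloct-6-en-1-ol | OC[C@@H](C)CCCC=C(C)C | intermediate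
7 | (S)-2,7-dimethyloct-6-enal | O=C[C@@H](C)CCCC=C(C)C | intermediate
8 | 3-methyltetronic acid (4-hydroxy-3-methylfuran-2(5H)-one) | CC1=C(O)COC1=O | starting material
9 | 4-methoxy-3-methylfuran-2(5H)-one | COC1=C(C)C(=O)OC1 | intermediate
10 | lithium 4-methoxy-3-methylfuran-2-olate (C-5 lithiated 9, formed in situ) | [Li+].[O-]c1occ(OC)c1C | intermediate
11 | 5-[(2S)-1-hydroxy-2,7-dimethyloct-6-en-1-yl]-4-methoxy-3-methylfuran-2(5H)-one (mixture at C-5 and C-1') | COC1=C(C)C(=O)OC1C(O)[C@@H](C)CCCC=C(C)C | intermediate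
12 | methanesulfonate of 11 (formed in situ) | COC1=C(C)C(=O)OC1C(OS(C)(=O)=O)[C@@H](C)CCCC=C(C)C | intermediate
13 | (5Z)-5-[(2S)-2,7-dimethyloct-6-en-1-ylidene]-4-methoxy-3-methylfuran-2(5H)-one | COC1=C(C)C(=O)O/C1=C\[C@@H](C)CCCC=C(C)C | intermediate
14 | di-tert-butyl 1-[(7S,8Z)-8-(3-methoxy-4-methyl-5-oxofuran-2(5H)-ylidene)-2,7-dimethyloct-1-en-3-yl]hydrazine-1,2-dicarboxylate (both C-3 epimers) | COC1=C(C)C(=O)O/C1=C\[C@@H](C)CCCC(N(NC(=O)OC(C)(C)C)C(=O)OC(C)(C)C)C(C)=C | intermediate
15 | 3-bromofuran | Brc1ccoc1 | starting material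
16 | 4-bromofuran-2-carbaldehyde | O=Cc1cc(Br)co1 | starting material
17 | furan-3-yllithium (formed in situ) | [Li]c1ccoc1 | intermediate
18 | (4-bromofuran-2-yl)(furan-3-yl)methanol (racemic) | OC(c1ccoc1)c1cc(Br)co1 | intermediate
19 | 4-bromo-2-(furan-3-ylmethyl)furan | Brc1coc(Cc2ccoc2)c1 | intermediate
20 | [5-(furan-3-ylmethyl)furan-3-yl]lithium (formed in situ) | [Li]c1coc(Cc2ccoc2)c1 | intermediate
21 | 5-(furan-3-ylmethyl)furan-3-carbaldehyde | O=Cc1coc(Cc2ccoc2)c1 | intermediate
22 | (5Z)-5-[(2S)-6-hydrazinyl-2,7-dimethyloct-7-en-1-ylidene]-4-methoxy-3-methylfuran-2(5H)-one (both C-6 epimers, held as trifluoroacetate salt, formed in situ) | COC1=C(C)C(=O)O/C1=C\[C@@H](C)CCCC(NN)C(C)=C | intermediate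
23 | (5Z)-5-[(2S)-6-{(2E)-2-[(5-(furan-3-ylmethyl)furan-3-yl)methylidene]hydrazinyl}-2,7-dimethyloct-7-en-1-ylidene]-4-methoxy-3-methylfuran-2(5H)-one (both C-6 epimers) | COC1=C(C)C(=O)O/C1=C\[C@@H](C)CCCC(N/N=C/c2coc(Cc3ccoc3)c2)C(C)=C | intermediate
24 | (5Z)-5-[(2S,6E)-9-diazenyl-9-[5-(furan-3-ylmethyl)furan-3-yl]-2,7-dimethylnon-6-en-1-ylidene]-4-methoxy-3-methylfuran-2(5H)-one (formed in situ) | COC1=C(C)C(=O)O/C1=C\[C@@H](C)CCC/C=C(\C)CC(N=N)c2coc(Cc3ccoc3)c2 | intermediate
25 | (5Z)-5-[(2S,6E)-9-[5-(furan-3-ylmethyl)furan-3-yl]-2,7-dimethylnon-6-en-1-ylidene]-4-methoxy-3-methylfuran-2(5H)-one | COC1=C(C)C(=O)O/C1=C\[C@@H](C)CCC/C=C(\C)CCc2coc(Cc3ccoc3)c2 | intermediate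
26 | (5Z)-5-[(2S,6E)-9-[5-(furan-3-ylmethyl)furan-3-yl]-2,7-dimethylnon-6-en-1-ylidene]-4-hydroxy-3-methylfuran-2(5H)-one | CC1=C(O)/C(=C/[C@@H](C)CCC/C=C(\C)CCc2coc(Cc3ccoc3)c2)OC1=O | target

**Step count and risks**

Total step count: 14.
Longest linear sequence: 10 steps (steps 1, 2, 3, 4, 6, 7, 8, 12, 13, 14, from compound 1).

The three steps most likely to fail:

Step 13. The acid and heat may degrade the two furans or the ylidene tetronate faster than the sigmatropic shift proceeds, the N–H hydrazone may tautomerise to an azo compound, or the chair preference may not be large enough to give clean E geometry. The fallback forms the same CH2–CH2 bond by cross-coupling; it sets out from 13 and 21 and comes back at 25. Selenium dioxide with tert-butyl hydroperoxide (CH2Cl2, rt) should oxidise the (E)-methyl group of the prenyl end of 13 to (5Z)-5-[(2S,6E)-8-hydroxy-2,7-dimethyloct-6-en-1-ylidene]-4-methoxy-3-methylfuran-2(5H)-one F1. MsCl, LiCl and 2,4,6-collidine in DMF at 0 °C should convert this without allylic transposition into (5Z)-5-[(2S,6E)-8-chloro-2,7-dimethyloct-6-en-1-ylidene]-4-methoxy-3-methylfuran-2(5H)-one F2. Separately, 21 is reduced with NaBH4 in MeOH to [5-(furan-3-ylmethyl)furan-3-yl]methanol F3, which is converted with MsCl, Et3N and LiCl in THF into 4-(chloromethyl)-2-(furan-3-ylmethyl)furan F4 and then, with zinc dust and LiCl in THF, into {[5-(furan-3-ylmethyl)furan-3-yl]methyl}zinc chloride F5. Negishi coupling of F5 with F2 (Pd(PPh3)4 cat., THF, rt) should take place at the unsubstituted allyl terminus with retention of the E geometry, and the lactone should tolerate the organozinc, to give 25.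

Step 12. The allylic hydrazine may be lost during Boc cleavage through acid-induced ionisation or addition at the isopropenyl group, or through air oxidation before it is captured by the aldehyde. The fallback unmasks the hydrazine reductively instead of by acidolysis; it sets out from 13 and comes back at 23. An ene reaction of 13 with bis(2,2,2-trichloroethyl) azodicarboxylate (toluene, 60–80 °C), a more reactive enophile, should give bis(2,2,2-trichloroethyl) 1-[(7S,8Z)-8-(3-methoxy-4-methyl-5-oxofuran-2(5H)-ylidene)-2,7-dimethyloct-1-en-3-yl]hydrazine-1,2-dicarboxylate F6. Zinc dust in acetic acid at rt then removes both carbamates to give hydrazine 22, which is condensed with 21 as in step 12 to give 23.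

Step 10. The furfuryl-type cation formed in TFA may alkylate the free α-positions of a second furan and lead to oligomers faster than the silane reduces it. The fallback removes the oxygen under basic conditions; it sets out from 18 and comes back at 19. MnO2 in CH2Cl2 should oxidise 18 to (4-bromofuran-2-yl)(furan-3-yl)methanone F7, and Wolff–Kishner reduction in the Huang-Minlon form (N2H4·H2O, KOH, diethylene glycol, 130 then 190 °C) should proceed through (4-bromofuran-2-yl)(furan-3-yl)methanone hydrazone F8 to give 19.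

**Further compounds**

F1 | step 13 | (5Z)-5-[(2S,6E)-8-hydroxy-2,7-dimethyloct-6-en-1-ylidene]-4-methoxy-3-methylfuran-2(5H)-one | COC1=C(C)C(=O)O/C1=C\[C@@H](C)CCC/C=C(\C)CO
F2 | step 13 | (5Z)-5-[(2S,6E)-8-chloro-2,7-dimethyloct-6-en-1-ylidene]-4-methoxy-3-methylfuran-2(5H)-one | COC1=C(C)C(=O)O/C1=C\[C@@H](C)CCC/C=C(\C)CCl
F3 | step 13 | [5-(furan-3-ylmethyl)furan-3-yl]methanol | OCc1coc(Cc2ccoc2)c1
F4 | step 13 | 4-(chloromethyl)-2-(furan-3-ylmethyl)furan | ClCc1coc(Cc2ccoc2)c1
F5 | step 13 | {[5-(furan-3-ylmethyl)furan-3-yl]methyl}zinc chloride | Cl[Zn]Cc1coc(Cc2ccoc2)c1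
F6 | step 12 | bis(2,2,2-trichloroethyl) 1-[(7S,8Z)-8-(3-methoxy-4-methyl-5-oxofuran-2(5H)-ylidene)-2,7-dimethyloct-1-en-3-yl]hydrazine-1,2-dicarboxylate | COC1=C(C)C(=O)O/C1=C\[C@@H](C)CCCC(N(NC(=O)OCC(Cl)(Cl)Cl)C(=O)OCC(Cl)(Cl)Cl)C(C)=C
F7 | step 10 | (4-bromofuran-2-yl)(furan-3-yl)methanone | O=C(c1ccoc1)c1cc(Br)co1
F8 | step 10 | (4-bromofuran-2-yl)(furan-3-yl)methanone hydrazone | NN=C(c1ccoc1)c1cc(Br)co1
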